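**Retrosynthetic overview**

1. Numbering used (briarane): C1(C15 Me)–C2(OAc)–C3–C4–C5(C16 Me)=C6(Cl)–C7(lactone O)–C8(OH; arm C17(C18 Me)–C19=O)–C9(OH)–C10–C11(C20 Me)–C12(OAc)–C13=C14–C1.
2. The ten-membered ring is closed last, at C3–C4, by alkylation of a C2/C3 β-keto sulfone with the C4 allylic bromide; before it the γ-lactone is made by an intramolecular Reformatsky reaction of an O7 2-bromopropanoate onto a C8 ketone.
3. The C8 ketone and the C9=C10 alkene come from a Meyer–Schuster rearrangement of a C10 alkynyl carbinol (C9–C10 by acetylide addition); C9–OH and H10 follow by epoxidation and titanocene-mediated reductive opening.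
4. The cyclohexene ring is made first, by the key [3+3] annulation: conjugate addition C1→C14 of β-keto ester 1 to propynal, then aldol C11→C12. Enabling feature: in the ring C1–C10–C11–C12–C13=C14, C10 lies between C1 and C11 and the C12 oxygen is allylic to the cis C13=C14 bond, so with C10 as a ketone C1 and C11 are the two α-carbons of one β-keto ester and C12–C14 is an ynal.
5. Ring order: cyclohexene (step 1); temporary lactone bridge C2(=O)–O–C12 across it (step 2; it fixes the C10 face and is opened in step 16); γ-lactone (step 12); ten-membered ring (step 19).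

Key step: step 1

Remark: C17 is α to the lactone carbonyl and epimerisable; the route assumes that the natural configuration (C18 methyl cis to the C8 oxygen, trans to C9) is the thermodynamic one, and prop-2-ynal is used as its commercial stabilised solution.

**Route**

Step 1
Reactants: 1 methyl 2-methyl-3-oxopentanoate; 2 prop-2-ynal
Product: 4 methyl (1S,3S,4R)-4-hydroxy-1,3-dimethyl-2-oxocyclohex-5-ene-1-carboxylate, via Michael adduct 3 (not isolated)
Conditions: 3,5-bis(trifluoromethyl)phenyl squaramide of 9-amino-9-deoxy-epi-quinine or of 9-amino-9-deoxy-epi-quinidine (5 mol%; the one that gives (2S)-3), toluene, −40 °C; then DBU (0.3 equiv), −20 to 0 °C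
Reagents that add atoms: none
Why: Proposed new method: the bifunctional catalyst deprotonates 1 and delivers its hydrogen-bonded enolate through C1 to the alkyne terminus C14 of 2 (trans-addition, so the kinetic enal 3 is Z), after which DBU enolises the C10 ketone towards C11, the only side that still carries hydrogen, and this enolate adds to the C12 aldehyde in a 6-(enolendo)-exo-trig aldol that closes the cyclohexene. The closest known reaction types are the cinchona-catalysed conjugate additions of α-substituted β-keto esters to alkynones and the amine-catalysed Michael/aldol [3+3] annulations of β-keto esters with enals. C1 is set by the catalyst (one enolate face is shielded in the ion pair; the required pseudoenantiomer is chosen by trial), while C11 and C12 follow from a chair-like transition state with a Z-enolate in which the C20 methyl, the aldehyde oxygen and the C15 methyl are equatorial and only the ester is axial, the same isomer being favoured thermodynamically under the reversible aldol conditions. The step needs 1,4- over 1,2-addition (soft, doubly stabilised donor; the aldehyde adduct is reversible), Z geometry of 3 (kinetic anti-addition; any E isomer can be returned by reversible conjugate addition of the amine) and regioselective enolisation (guaranteed by the quaternary C1).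

Step 2
Reactants: 4 methyl (1S,3S,4R)-4-hydroxy-1,3-dimethyl-2-oxocyclohex-5-ene-1-carboxylate
Product: 5 (1R,4S,6S)-4,6-dimethyl-2-oxabicyclo[2.2.2]oct-7-ene-3,5-dione
Conditions: Ti(OiPr)4 (10 mol%), toluene, 45 °C, 5 Å molecular sieves
Reagents that add atoms: none
Why: Intramolecular transesterification (lactonisation) of the cis-1,4 ester and hydroxyl through a boat gives the bridged lactone without touching a stereocentre; the temperature is kept low because 5 is a β-acyloxy ketone and a formal pyrone cycloadduct.

Step 3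
Reactants: 6 4-methylfuran-2(5H)-one
Product: 7 3-chloro-4-methylfuran-2(5H)-one
Conditions: PhICl2, pyridine, CH2Cl2, 0 to 25 °C
Reagents that add atoms: iodobenzene dichloride ClI(Cl)c1ccccc1
Why: α-Chlorination of the enoate by chlorine addition and pyridine-mediated loss of HCl (addition–elimination), a standard route to α-halo butenolides; the ring later guarantees the C4/C7-cis geometry of C5=C6.

Step 4
Reactants: 7 3-chloro-4-methylfuran-2(5H)-one
Product: 9 (2E)-4-[tert-butyl(diphenyl)silyl]oxy-2-chloro-N-methoxy-N,3-dimethylbut-2-enamide, via hydroxy amide 8 (not isolated)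
Conditions: AlMe3, MeNH(OMe)·HCl, CH2Cl2, 0 °C; then t-BuPh2SiCl, imidazole, DMF, 0 °C
Reagents that add atoms: N,O-dimethylhydroxylamine hydrochloride CNOC.Cl; tert-butyl(chloro)diphenylsilane CC(C)(C)[Si](Cl)(c1ccccc1)c1ccccc1
Why: Weinreb aminolysis of the lactone with the aluminium amide, followed by silylation of the liberated primary alcohol before it can re-lactonise; the alkene geometry is that of the ring.

Step 5
Reactants: 9 (2E)-4-[tert-butyl(diphenyl)silyl]oxy-2-chloro-N-methoxy-N,3-dimethylbut-2-enamide
Product: 10 (2E)-4-[tert-butyl(diphenyl)silyl]oxy-2-chloro-3-methylbut-2-enal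
Conditions: i-Bu2AlH, THF, −78 °C
Reagents that add atoms: none
Why: Hydride reduction of a Weinreb amide stops at the aldehyde through the stable chelated hemiaminal.

Step 6
Reactants: 10 (2E)-4-[tert-butyl(diphenyl)silyl]oxy-2-chloro-3-methylbut-2-enal; 11 ethynyl(trimethyl)silane
Product: 12 (3R,4E)-6-[tert-butyl(diphenyl)silyl]oxy-4-chloro-5-methyl-1-(trimethylsilyl)hex-4-en-1-yn-3-ol
Conditions: (R,R)-ProPhenol (10 mol%), Ph3PO (20 mol%), Me2Zn (3 equiv), toluene, 4 °C
Reagents that add atoms: none
Why: Zinc/ProPhenol-catalysed asymmetric alkynylation of an α,β-unsaturated aldehyde; the dinuclear zinc catalyst selects the aldehyde face and sets C7 as R (the ligand antipode would give 7S, so the ligand hand is chosen accordingly).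

Step 7
Reactants: 12 (3R,4E)-6-[tert-butyl(diphenyl)silyl]oxy-4-chloro-5-methyl-1-(trimethylsilyl)hex-4-en-1-yn-3-ol
Product: 13 triethylsilyl ether of 12
Conditions: Et3SiCl, imidazole, CH2Cl2, 0 °C
Reagents that add atoms: chlorotriethylsilane CC[Si](Cl)(CC)CC
Why: Standard silylation of the secondary propargylic alcohol, needed so that only the tertiary carbinol rearranges in step 9.

Step 8
Reactants: 13 triethylsilyl ether of 12; 5 (1R,4S,6S)-4,6-dimethyl-2-oxabicyclo[2.2.2]oct-7-ene-3,5-dione
Product: 15 C10 alkynyl carbinol on the bridged lactone, via lithium acetylide 14 (not isolated)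
Conditions: 13, MeLi·LiBr, THF, 0 to 25 °C; LaCl3·2LiCl, −78 °C; then 5, −78 °C; AcOH quench
Reagents that add atoms: none
Why: MeLi cleaves the C–SiMe3 bond to the acetylide 14, which with the lanthanum salt (to suppress enolisation and β-elimination of 5) adds 1,2 to the ketone faster than to the lactone; the carbinol configuration (attack anti to the C20 methyl is expected) is erased in step 9.

Step 9
Reactants: 15 C10 alkynyl carbinol on the bridged lactone
Product: 16 (E)-enone with C8 ketone and exocyclic C9=C10
Conditions: Ph3PAuNTf2 (2 mol%), MeOH (1 equiv), toluene, 25 °C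
Reagents that add atoms: none
Why: Gold-catalysed Meyer–Schuster rearrangement of the tertiary propargylic alcohol moves the oxygen from C10 to C8; the E isomer (C8 cis to C11, away from the bridgehead C1 whose methyl lies in the alkene plane) is the thermodynamic enone.

Step 10
Reactants: 16 (E)-enone with C8 ketone and exocyclic C9=C10
Product: 17 α-hydroxy enone (free 7R alcohol)
Conditions: HF·pyridine, pyridine, THF, 0 °C
Reagents that add atoms: none
Why: Buffered fluoride cleaves the secondary triethylsilyl ether selectively beside the primary tert-butyldiphenylsilyl ether, without base that could enolise C7.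

Step 11
Reactants: 17 α-hydroxy enone (free 7R alcohol); 18 2-bromopropanoyl bromide
Product: 19 O7 2-bromopropanoate of 17
Conditions: pyridine, CH2Cl2, −20 °C
Reagents that add atoms: none
Why: Acylation of the α-hydroxy ketone with an acid bromide under mild base; the CHBr centre is inconsequential.

Step 12
Reactants: 19 O7 2-bromopropanoate of 17
Product: 20 β-hydroxy γ-lactone carrying the C9=C10 alkene
Conditions: Zn dust (Me3SiCl-activated), THF, 25 °C
Reagents that add atoms: none
Why: Intramolecular Reformatsky reaction (5-exo-trig): the zinc enolate tethered to O7 adds to the C8 ketone from the face that puts the bulky C9 alkenyl group trans to C6 on the new lactone, which gives the C8 hydroxyl cis to C6; C17 is epimerisable and is expected to settle with its methyl trans to C9.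

Step 13
Reactants: 20 β-hydroxy γ-lactone carrying the C9=C10 alkene
Product: 21 9,10-epoxide of 20
Conditions: mCPBA, NaHCO3, CH2Cl2, 0 °C
Reagents that add atoms: 3-chloroperoxybenzoic acid OOC(=O)c1cccc(Cl)c1
Why: Prilezhaev epoxidation: the trisubstituted, hydroxyl-flanked C9=C10 alkene should react faster than the bridging disubstituted alkene and the chloroalkene, and the peracid approaches the exocyclic alkene of the rigid bicycle anti to the C20 methyl (lactone-bridge side), which sets C9.

Step 14
Reactants: 21 9,10-epoxide of 20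
Product: 22 8,9-diol with H10 trans to the C15 methyl
Conditions: Cp2TiCl2 (20 mol%), Mn, 2,4,6-collidine·HCl, 1,4-cyclohexadiene, THF, 25 °C
Reagents that add atoms: none
Why: Titanocene-mediated reductive epoxide opening (Cp2TiCl, trivalent titanium, formed by Mn): homolysis gives the tertiary C10 radical with the oxygen kept on C9, and hydrogen-atom transfer from the diene arrives anti to the C20 methyl, setting C10.

Step 15
Reactants: 22 8,9-diol with H10 trans to the C15 methyl
Product: 23 C9 tert-butyldimethylsilyl ether of 22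
Conditions: t-BuMe2SiOTf, 2,6-lutidine, CH2Cl2, −78 °C
Reagents that add atoms: tert-butyldimethylsilyl trifluoromethanesulfonate CC(C)(C)[Si](C)(C)OS(=O)(=O)C(F)(F)F
Why: Silylation at low temperature discriminates the secondary C9 hydroxyl from the tertiary C8 hydroxyl; the free C9 hydroxyl would otherwise allow lactone migration from O7 to O9 under base.

Step 16
Reactants: 23 C9 tert-butyldimethylsilyl ether of 22
Product: 24 β-keto sulfone with C2 ketone, C3H2SO2Ph and free C12 hydroxyl
Conditions: PhSO2CH3/n-BuLi (5 equiv), THF, −78 to −30 °C; AcOH quench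
Reagents that add atoms: methyl phenyl sulfone CS(=O)(=O)c1ccccc1
Why: Acylation of a sulfonyl carbanion by a lactone: the strained, non-enolisable bridged lactone is opened at C2, while the γ-lactone is shielded by the neighbouring C8 alkoxide formed first (which also rules out β-elimination); no stereocentre is formed.

Step 17
Reactants: 24 β-keto sulfone with C2 ketone, C3H2SO2Ph and free C12 hydroxyl
Product: 25 C4 primary allylic alcohol
Conditions: Bu4NF/AcOH (1:1), THF, 0 °C
Reagents that add atoms: none
Why: Buffered fluoride cleaves the unhindered primary tert-butyldiphenylsilyl ether faster than the hindered secondary silyl ether at C9.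

Step 18
Reactants: 25 C4 primary allylic alcohol
Product: 26 C4 allylic bromide
Conditions: CBr4, PPh3, CH2Cl2, −30 °C
Reagents that add atoms: carbon tetrabromide BrC(Br)(Br)Br
Why: Appel bromination of the primary allylic alcohol (SN2, no allylic transposition); the hindered secondary C12 and tertiary C8 hydroxyls should not react at low temperature.

Step 19
Reactants: 26 C4 allylic bromide
Product: 27 ten-membered β-keto sulfone (C3 epimers)
Conditions: Cs2CO3, DMF, 0.002 M (syringe-pump addition), 25 °C
Reagents that add atoms: none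
Why: Intramolecular C-alkylation of the β-keto sulfone anion by the allylic bromide (SN2, 10-exo-tet) under high dilution closes the ten-membered ring; the cis C4/C7 arrangement on C5=C6 pre-organises the chain, and the C3 centre is removed in step 20.

Step 20
Reactants: 27 ten-membered β-keto sulfone (C3 epimers)
Product: 28 C2 ketone
Conditions: SmI2, THF/MeOH, −78 °C
Reagents that add atoms: none
Why: Reductive desulfonylation of an α-sulfonyl ketone by samarium diiodide (divalent samarium); the lactone, vinyl chloride and silyl ether are inert at this temperature.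

Step 21
Reactants: 28 C2 ketone
Product: 29 (2S,12R)-diol
Conditions: (R)-2-methyl-CBS-oxazaborolidine (20 mol%), catecholborane, toluene, −40 °C
Reagents that add atoms: none
Why: Corey–Bakshi–Shibata reduction: the (R)-oxazaborolidine differentiates the quaternary C1 side from the C3 methylene and should deliver hydride to give 2S under reagent control.

Step 22
Reactants: 29 (2S,12R)-diol
Product: 30 2,12-diacetate with C9 silyl ether
Conditions: Ac2O, DMAP, pyridine, 25 °C
Reagents that add atoms: acetic anhydride CC(=O)OC(C)=O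
Why: Acetylation of the two secondary alcohols; the hindered tertiary C8 hydroxyl should not react.

Step 23
Reactants: 30 2,12-diacetate with C9 silyl ether
Product: 31 CNP0296164.1
Conditions: HF·pyridine, pyridine, THF, 25 °C
Reagents that add atoms: none
Why: Desilylation under non-basic fluoride conditions leaves the acetates and the lactone untouched and avoids acyl migration to the liberated C9 hydroxyl.

**Compound list**

1 | methyl 2-methyl-3-oxopentanoate (racemic) | CCC(=O)C(C)C(=O)OC | starting material
2 | prop-2-ynal | C#CC=O | starting material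
3 | methyl (2S)-2-methyl-3-oxo-2-[(1Z)-3-oxoprop-1-en-1-yl]pentanoate | CCC(=O)[C@](C)(/C=C\C=O)C(=O)OC | intermediate (not isolated)
4 | methyl (1S,3S,4R)-4-hydroxy-1,3-dimethyl-2-oxocyclohex-5-ene-1-carboxylate | O=C1[C@@H](C)[C@H](O)C=C[C@]1(C)C(=O)OC | intermediate
5 | (1R,4S,6S)-4,6-dimethyl-2-oxabicyclo[2.2.2]oct-7-ene-3,5-dione | O=C1[C@@H](C)[C@@H]2OC(=O)[C@@]1(C)C=C2 | intermediate
6 | 4-methylfuran-2(5H)-one | CC1=CC(=O)OC1 | starting material
7 | 3-chloro-4-methylfuran-2(5H)-one | CC1=C(Cl)C(=O)OC1 | intermediate
8 | (2E)-2-chloro-4-hydroxy-N-methoxy-N,3-dimethylbut-2-enamide | CON(C)C(=O)/C(Cl)=C(\CO)C | intermediate (not isolated)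
9 | (2E)-4-[tert-butyl(diphenyl)silyl]oxy-2-chloro-N-methoxy-N,3-dimethylbut-2-enamide | CON(C)C(=O)/C(Cl)=C(\CO[Si](c1ccccc1)(c1ccccc1)C(C)(C)C)C | intermediate
10 | (2E)-4-[tert-butyl(diphenyl)silyl]oxy-2-chloro-3-methylbut-2-enal | O=C/C(Cl)=C(\CO[Si](c1ccccc1)(c1ccccc1)C(C)(C)C)C | intermediate
11 | ethynyl(trimethyl)silane | C#C[Si](C)(C)C | starting material
12 | (3R,4E)-6-[tert-butyl(diphenyl)silyl]oxy-4-chloro-5-methyl-1-(trimethylsilyl)hex-4-en-1-yn-3-ol | C[Si](C)(C)C#C[C@@H](O)/C(Cl)=C(\CO[Si](c1ccccc1)(c1ccccc1)C(C)(C)C)C | intermediate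
13 | triethylsilyl ether of 12 | C[Si](C)(C)C#C[C@@H](O[Si](CC)(CC)CC)/C(Cl)=C(\CO[Si](c1ccccc1)(c1ccccc1)C(C)(C)C)C | intermediate
14 | lithium acetylide from 13 (C-desilylated) | [Li]C#C[C@@H](O[Si](CC)(CC)CC)/C(Cl)=C(\CO[Si](c1ccccc1)(c1ccccc1)C(C)(C)C)C | intermediate (not isolated)
15 | C10 alkynyl carbinol: lactone 5 with C10(OH)–C9≡C8–C7(OSiEt3; 7R)–C6(Cl)=C5(Me)–C4H2OSiPh2t-Bu, hydroxyl on the side of the C20 methyl | CC(C)(C)[Si](c1ccccc1)(c1ccccc1)OC/C(C)=C(/Cl)[C@H](O[Si](CC)(CC)CC)C#C[C@]1(O)[C@@H](C)[C@@H]2OC(=O)[C@@]1(C)C=C2 | intermediate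
16 | (E)-enone: C8 ketone conjugated to C9=C10 exocyclic to the bridged lactone (C8 cis to C11), 7R triethylsilyl ether | CC(C)(C)[Si](c1ccccc1)(c1ccccc1)OC/C(C)=C(/Cl)[C@H](O[Si](CC)(CC)CC)C(=O)/C=C1\[C@@H](C)[C@@H]2OC(=O)[C@@]1(C)C=C2 | intermediate
17 | α-hydroxy enone (free 7R alcohol) | CC(C)(C)[Si](c1ccccc1)(c1ccccc1)OC/C(C)=C(/Cl)[C@H](O)C(=O)/C=C1\[C@@H](C)[C@@H]2OC(=O)[C@@]1(C)C=C2 | intermediate
18 | 2-bromopropanoyl bromide (racemic) | CC(Br)C(=O)Br | starting material
19 | O7 2-bromopropanoate of 17 (CHBr epimers) | CC(C)(C)[Si](c1ccccc1)(c1ccccc1)OC/C(C)=C(/Cl)[C@H](OC(=O)C(C)Br)C(=O)/C=C1\[C@@H](C)[C@@H]2OC(=O)[C@@]1(C)C=C2 | intermediate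
20 | β-hydroxy γ-lactone (C7–O–C19(=O)–C17(Me)–C8(OH); C7, C8, C17 as in the target) with C9=C10 alkene and bridged lactone | CC(C)(C)[Si](c1ccccc1)(c1ccccc1)OC/C(C)=C(/Cl)[C@@H]1OC(=O)[C@H](C)[C@@]1(O)/C=C1\[C@@H](C)[C@@H]2OC(=O)[C@@]1(C)C=C2 | intermediate
21 | 9,10-epoxide of 20 (oxygen anti to the C20 methyl; C9 as in the target) | CC(C)(C)[Si](c1ccccc1)(c1ccccc1)OC/C(C)=C(/Cl)[C@@H]1OC(=O)[C@H](C)[C@@]1(O)[C@H]3O[C@@]31[C@@H](C)[C@@H]2OC(=O)[C@@]1(C)C=C2 | intermediate
22 | 8,9-diol with H10 trans to the C15 methyl (C8, C9, C10 as in the target) | CC(C)(C)[Si](c1ccccc1)(c1ccccc1)OC/C(C)=C(/Cl)[C@@H]1OC(=O)[C@H](C)[C@@]1(O)[C@@H](O)[C@H]1[C@@H](C)[C@@H]2OC(=O)[C@@]1(C)C=C2 | intermediate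
23 | C9 tert-butyldimethylsilyl ether of 22 | CC(C)(C)[Si](c1ccccc1)(c1ccccc1)OC/C(C)=C(/Cl)[C@@H]1OC(=O)[C@H](C)[C@@]1(O)[C@@H](O[Si](C)(C)C(C)(C)C)[C@H]1[C@@H](C)[C@@H]2OC(=O)[C@@]1(C)C=C2 | intermediate
24 | β-keto sulfone: bridged lactone opened to C2(=O)–C3H2–SO2Ph, free C12 hydroxyl | CC(C)(C)[Si](c1ccccc1)(c1ccccc1)OC/C(C)=C(/Cl)[C@@H]1OC(=O)[C@H](C)[C@@]1(O)[C@@H](O[Si](C)(C)C(C)(C)C)[C@H]1[C@@H](C)[C@H](O)C=C[C@]1(C)C(=O)CS(=O)(=O)c1ccccc1 | intermediate
25 | C4 primary allylic alcohol from 24 | OC/C(C)=C(/Cl)[C@@H]1OC(=O)[C@H](C)[C@@]1(O)[C@@H](O[Si](C)(C)C(C)(C)C)[C@H]1[C@@H](C)[C@H](O)C=C[C@]1(C)C(=O)CS(=O)(=O)c1ccccc1 | intermediate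
26 | C4 allylic bromide | BrC/C(C)=C(/Cl)[C@@H]1OC(=O)[C@H](C)[C@@]1(O)[C@@H](O[Si](C)(C)C(C)(C)C)[C@H]1[C@@H](C)[C@H](O)C=C[C@]1(C)C(=O)CS(=O)(=O)c1ccccc1 | intermediate
27 | ten-membered β-keto sulfone (C2 ketone, 3-phenylsulfonyl as C3 epimers, 8-OH, 9-silyl ether, 12-OH) | O=C1C(S(=O)(=O)c3ccccc3)C/C(C)=C(/Cl)[C@@H]2OC(=O)[C@H](C)[C@@]2(O)[C@@H](O[Si](C)(C)C(C)(C)C)[C@H]2[C@@H](C)[C@H](O)C=C[C@@]21C | intermediate
28 | C2 ketone after desulfonylation | O=C1CC/C(C)=C(/Cl)[C@@H]2OC(=O)[C@H](C)[C@@]2(O)[C@@H](O[Si](C)(C)C(C)(C)C)[C@H]2[C@@H](C)[C@H](O)C=C[C@@]21C | intermediate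
29 | (2S,12R)-diol with C9 silyl ether | O[C@H]1CC/C(C)=C(/Cl)[C@@H]2OC(=O)[C@H](C)[C@@]2(O)[C@@H](O[Si](C)(C)C(C)(C)C)[C@H]2[C@@H](C)[C@H](O)C=C[C@@]21C | intermediate
30 | 2,12-diacetate with C9 silyl ether | CC(=O)O[C@H]1CC/C(C)=C(/Cl)[C@@H]2OC(=O)[C@H](C)[C@@]2(O)[C@@H](O[Si](C)(C)C(C)(C)C)[C@H]2[C@@H](C)[C@H](OC(C)=O)C=C[C@@]21C | intermediate
31 | CNP0296164.1 | CC(=O)O[C@H]1CC/C(C)=C(/Cl)[C@@H]2OC(=O)[C@H](C)[C@@]2(O)[C@@H](O)[C@H]2[C@@H](C)[C@H](OC(C)=O)C=C[C@@]21C | target

**Totals and risks**

Total step count: 23. Longest linear sequence: 21 steps (steps 3–7 to alkyne 13, then steps 8–23).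

Steps most likely to fail:

1. Step 1 (labelled step). The enantiofacial control of the conjugate addition may be eroded by a fast uncatalysed background addition to the very electrophilic ynal, and part of the enal may be lost as the E isomer or by polymerisation. Fallback with known reactions only: setting out again from 1 and 2, the annulation is run with an achiral amine (Et3N, then DBU) to give the racemate, rac-4 F1. Lipase-catalysed kinetic resolution (Burkholderia cepacia lipase, vinyl acetate, t-BuOMe) should acylate the (4R)-alcohol to methyl (1S,3S,4R)-4-acetoxy-1,3-dimethyl-2-oxocyclohex-5-ene-1-carboxylate F2. F2 is separated from the unreacted antipode and deacylated by lipase-catalysed butanolysis (Candida antarctica lipase B, n-BuOH); the route is re-entered at 4.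

2. Step 19. Closure of the strained ten-membered ring may lose out to intermolecular alkylation (oligomers) or to O-alkylation of the enolate. Fallback: setting out from 25, the primary alcohol is converted selectively (ClCO2Me, pyridine, −20 °C) into the C4 allylic methyl carbonate of 25 F3. F3 is cyclised by palladium-catalysed allylic alkylation (Pd(PPh3)4, zerovalent palladium, THF, high dilution): ionisation gives a π-allyl complex and methoxide, which deprotonates the β-keto sulfone, and attack at the less substituted terminus C4 returns to 27 without a discrete bromide.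

3. Step 13. The peracid may attack the bridging C13=C14 alkene or the wrong face of C9=C10. Fallback: setting out from 20, hydroxyl-directed epoxidation with VO(acac)2 (5 mol%) and t-BuOOH in CH2Cl2 at 0 °C delivers oxygen through the vanadium alkoxide of the C8 hydroxyl, so only the allylic C9=C10 alkene is oxidised and the control element changes from steric approach of a free peracid to directed delivery; it returns to 21 and makes no new compound.

**Further compounds**

F1 | step 1 | rac-4 (racemate; relative configuration as in 4) | O=C1[C@@H](C)[C@H](O)C=C[C@]1(C)C(=O)OC.O=C1[C@H](C)[C@@H](O)C=C[C@@]1(C)C(=O)OC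
F2 | step 1 | methyl (1S,3S,4R)-4-acetoxy-1,3-dimethyl-2-oxocyclohex-5-ene-1-carboxylate | O=C1[C@@H](C)[C@H](OC(C)=O)C=C[C@]1(C)C(=O)OC
F3 | step 19 | C4 allylic methyl carbonate of 25 | COC(=O)OC/C(C)=C(/Cl)[C@@H]1OC(=O)[C@H](C)[C@@]1(O)[C@@H](O[Si](C)(C)C(C)(C)C)[C@H]1[C@@H](C)[C@H](O)C=C[C@]1(C)C(=O)CS(=O)(=O)c1ccccc1
F0 | step 13 | none | none
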